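**Retrosynthetic overview**
1. Target 17 ⇐ tri-O-benzyl isoflavan 15 (hydrogenolysis, then air: ring B hydroquinone → quinone, ring A 6-OH freed) ⇐ lactol 14 (deoxygenation at C2).
2. 14 ⇐ o-quinone methide 12 (ring A, released from sulfone 6) + arylacetaldehyde 11 (ring B with C2 and C3): amine-catalysed enantioselective formal oxa-[4+2] that makes C3–C4 and O1–C2 and sets C3.
3. Enabling feature: on ring A the ring oxygen O1 (on C8a) is ortho to C4a, which carries the benzylic C4, so O1=C8a–C4a=C4 is a latent o-quinone methide; C3 (bearing ring B) and C2 (O-bound) are the α- and carbonyl carbons of an arylacetaldehyde. O1 is also para to the C6 oxygen, so rings A and B share one 2,3-dimethoxy-1,4-dioxygenated pattern and are unveiled together.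
4. Fragments: 6 from 4-hydroxy-2,3-dimethoxybenzaldehyde (4 steps); 11 from 2,3-dimethoxy-1,4-benzoquinone (3 steps).
5. Ring order: rings A and B are bought as six-membered carbocycles; the pyran ring (O1, C2, C3, C4, C4a, C8a) is the only ring made and is closed last, in step 8.

Key step: step 8

Assumption: 4-hydroxy-2,3-dimethoxybenzaldehyde and 2,3-dimethoxy-1,4-benzoquinone are taken as catalogue compounds; the stereocentre of the target is 3S by CIP (C2 > ring-B carbon > C4 > H).

Step 1
Reactants: 1 4-hydroxy-2,3-dimethoxybenzaldehyde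
Product: 2 4-(benzyloxy)-2,3-dimethoxybenzaldehyde
Conditions: BnBr, K2CO3, DMF, rt
Reagents that add atoms: benzyl bromide BrCc1ccccc1
Why: Williamson ether synthesis, in which the only acidic OH is the phenol para to the formyl group, so its phenoxide should be O-benzylated cleanly while the aldehyde is untouched.

Step 2
Reactants: 2 4-(benzyloxy)-2,3-dimethoxybenzaldehyde
Product: 4 4-(benzyloxy)-2,3-dimethoxyphenol, via aryl formate 3 (not isolated)
Conditions: mCPBA, CH2Cl2, 0 °C → rt; aq. NaHCO3/Na2S2O3 wash; then K2CO3 (cat.), MeOH, rt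
Reagents that add atoms: mCPBA OOC(=O)c1cccc(Cl)c1
Why: Dakin-type Baeyer–Villiger oxidation, in which the electron-rich aryl group (ortho-OMe, para-OBn) migrates to give formate 3, which methanol then transesterifies to the phenol while the benzyl and methyl ethers are inert.

Step 3
Reactants: 4 4-(benzyloxy)-2,3-dimethoxyphenol
Product: 5 4-(benzyloxy)-6-(hydroxymethyl)-2,3-dimethoxyphenol
Conditions: 37% aq. HCHO (excess), NaOH (1.0 equiv), H2O/THF, 0 °C → rt, N2; then AcOH
Reagents that add atoms: formaldehyde C=O
Why: Lederer–Manasse hydroxymethylation, in which the phenoxide of 4 has a single free ortho position (C6, also para to the 3-OMe) and a blocked para position, so formaldehyde should enter only there, with room temperature and excess formaldehyde holding back diarylmethane formation.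

Step 4
Reactants: 5 4-(benzyloxy)-6-(hydroxymethyl)-2,3-dimethoxyphenol
Product: 6 4-(benzyloxy)-2,3-dimethoxy-6-[(4-methylbenzenesulfonyl)methyl]phenol
Conditions: TolSO2Na (2 equiv), HCO2H/H2O, rt
Reagents that add atoms: sodium p-toluenesulfinate [Na+].[O-]S(=O)c1ccc(C)cc1
Why: Acid-promoted benzylic substitution (SN1 through the o-hydroxy/p-methoxy-stabilized benzylic cation) with sulfinate as S-nucleophile should give the bench-stable sulfone, the usual o-quinone methide precursor.

Step 5
Reactants: 7 2,3-dimethoxy-1,4-benzoquinone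
Product: 8 2,3-dimethoxy-5-(prop-2-en-1-yl)benzene-1,4-diol
Conditions: allylSnBu3, BF3·OEt2, CH2Cl2, −78 °C, N2; dil. HCl work-up
Reagents that add atoms: allyltributylstannane C=CC[Sn](CCCC)(CCCC)CCCC
Why: Lewis acid-promoted allylation of a quinone with an allylstannane (allyl transfer followed by aromatization to the hydroquinone), in which the two free ring positions of 7 are equivalent, so a single regioisomer should result.

Step 6
Reactants: 8 2,3-dimethoxy-5-(prop-2-en-1-yl)benzene-1,4-diol
Product: 9 1,4-bis(benzyloxy)-2,3-dimethoxy-5-(prop-2-en-1-yl)benzene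
Conditions: BnBr, K2CO3, DMF, 50 °C, N2
Reagents that add atoms: benzyl bromide BrCc1ccccc1
Why: Double Williamson ether synthesis caps both hydroquinone oxygens, which stops air oxidation to the allylquinone and keeps the oxygen ortho to the side chain from forming a lactol later.

Step 7
Reactants: 9 1,4-bis(benzyloxy)-2,3-dimethoxy-5-(prop-2-en-1-yl)benzene
Product: 11 2-[2,5-bis(benzyloxy)-3,4-dimethoxyphenyl]acetaldehyde, via vicinal diol 10 (not isolated)
Conditions: OsO4 (2 mol %), NaIO4, 2,6-lutidine, dioxane/H2O, rt; used crude at once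
Reagents that add atoms: sodium periodate [Na+].[O-][I](=O)(=O)=O (terminal oxidant; the aldehyde oxygen is delivered through osmium tetroxide O=[Os](=O)(=O)=O)
Why: Lemieux–Johnson oxidation (catalytic dihydroxylation to diol 10, then periodate glycol cleavage) should shorten the allyl group to the arylacetaldehyde without touching the electron-rich arene or the benzyl ethers.

Step 8
Reactants: 6 4-(benzyloxy)-2,3-dimethoxy-6-[(4-methylbenzenesulfonyl)methyl]phenol; 11 2-[2,5-bis(benzyloxy)-3,4-dimethoxyphenyl]acetaldehyde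
Product: 14 (3S)-6-(benzyloxy)-3-[2,5-bis(benzyloxy)-3,4-dimethoxyphenyl]-7,8-dimethoxy-3,4-dihydro-2H-chromen-2-ol (mixture of C2 epimers), via o-quinone methide 12 (not isolated), via hydroxy aldehyde 13 (not isolated)
Conditions: (S)-α,α-diphenylprolinol trimethylsilyl ether (20 mol %), sat. aq. NaHCO3, CH2Cl2, 0 °C → rt
Reagents that add atoms: none
Why: Bicarbonate deprotonates the phenol of 6 and p-toluenesulfinate is expelled to give o-quinone methide 12 (the oxadiene O1=C8a–C4a=C4) in low stationary concentration, while the catalyst condenses with 11 to the E-enamine, whose β-carbon (future C3) adds to the unsubstituted methide carbon (future C4) in a Michael addition that re-aromatizes ring A. Hydrolysis of the iminium ion frees aldehyde 13, and the liberated phenol oxygen O1 closes the pyran ring onto C2 by 6-exo-trig hemiacetalization, so the whole event is a stepwise formal inverse-demand oxa-[4+2] annulation that makes C3–C4 and O1–C2 in one flask. The closest known reaction type is the diarylprolinol silyl ether-catalysed Michael/hemiacetalization of aldehydes with o-quinone methides released from 2-(sulfonylmethyl)phenols, which gives chroman-2-ols. C3 is set by the catalyst: the diphenyl(trimethylsilyloxy)methyl group screens one face of the s-trans E-enamine, the methide attacks the open Si face, and by analogy with Michael additions of this catalyst the (S)-enantiomer should give 3S (the (R)-catalyst is equally available), whereas the anomeric C2 is uncontrolled and is deleted in step 9. The step needs C-alkylation of the enamine to outrun N-alkylation of the catalyst, methide oligomerization and aldol self-condensation of 11, which the slow biphasic release of 12 from the sulfone and the soft conjugated enamine should secure. The 6-O-benzyl group stops 12 from tautomerizing to a p-quinone, and the O-benzyl group ortho to the side chain on ring B leaves O1 as the only phenol able to close a lactol, so only the six-membered ring can form.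

Step 9
Reactants: 14 (3S)-6-(benzyloxy)-3-[2,5-bis(benzyloxy)-3,4-dimethoxyphenyl]-7,8-dimethoxy-3,4-dihydro-2H-chromen-2-ol
Product: 15 (3S)-6-(benzyloxy)-3-[2,5-bis(benzyloxy)-3,4-dimethoxyphenyl]-7,8-dimethoxy-3,4-dihydro-2H-chromene
Conditions: Et3SiH, BF3·OEt2, CH2Cl2, −78 → −40 °C
Reagents that add atoms: none
Why: Ionic hydrogenation of a lactol (Lewis acid ionization to the cyclic oxocarbenium ion, then hydride delivery from the silane) should remove the C2 hydroxyl at low temperature, where hydride capture should outrun loss of the C3 proton, so the C3 configuration is kept and the benzyl ethers survive.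

Step 10
Reactants: 15 (3S)-6-(benzyloxy)-3-[2,5-bis(benzyloxy)-3,4-dimethoxyphenyl]-7,8-dimethoxy-3,4-dihydro-2H-chromene
Product: 17 2-[(3S)-6-hydroxy-7,8-dimethoxy-3,4-dihydro-2H-chromen-3-yl]-5,6-dimethoxycyclohexa-2,5-diene-1,4-dione (CNP0302517.1), via hydroquinone 16 (not isolated)
Conditions: H2 (1 atm), 10% Pd/C, EtOAc, rt; filter; then O2 (air), SiO2, EtOAc, rt
Reagents that add atoms: none
Why: Hydrogenolysis of the three benzyl ethers followed by autoxidation, in which only ring B emerges as a free 1,4-hydroquinone that dioxygen should oxidize to the quinone, whereas ring A is a mono-phenol whose para oxygen is the ring ether O1, and the neutral medium avoids quinone/quinone methide tautomerization that would endanger C3.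

**Compound list**
1 | 4-hydroxy-2,3-dimethoxybenzaldehyde | O=Cc1ccc(O)c(OC)c1OC | starting material
2 | 4-(benzyloxy)-2,3-dimethoxybenzaldehyde | O=Cc1ccc(OCc2ccccc2)c(OC)c1OC | intermediate
3 | 4-(benzyloxy)-2,3-dimethoxyphenyl formate | O=COc1ccc(OCc2ccccc2)c(OC)c1OC | intermediate
4 | 4-(benzyloxy)-2,3-dimethoxyphenol | Oc1ccc(OCc2ccccc2)c(OC)c1OC | intermediate
5 | 4-(benzyloxy)-6-(hydroxymethyl)-2,3-dimethoxyphenol | OCc1cc(OCc2ccccc2)c(OC)c(OC)c1O | intermediate
6 | 4-(benzyloxy)-2,3-dimethoxy-6-[(4-methylbenzenesulfonyl)methyl]phenol | Cc1ccc(cc1)S(=O)(=O)Cc1cc(OCc2ccccc2)c(OC)c(OC)c1O | intermediate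
7 | 2,3-dimethoxy-1,4-benzoquinone | COC1=C(OC)C(=O)C=CC1=O | starting material
8 | 2,3-dimethoxy-5-(prop-2-en-1-yl)benzene-1,4-diol | C=CCc1cc(O)c(OC)c(OC)c1O | intermediate
9 | 1,4-bis(benzyloxy)-2,3-dimethoxy-5-(prop-2-en-1-yl)benzene | C=CCc1cc(OCc2ccccc2)c(OC)c(OC)c1OCc1ccccc1 | intermediate
10 | 3-[2,5-bis(benzyloxy)-3,4-dimethoxyphenyl]propane-1,2-diol (racemic) | OCC(O)Cc1cc(OCc2ccccc2)c(OC)c(OC)c1OCc1ccccc1 | intermediate
11 | 2-[2,5-bis(benzyloxy)-3,4-dimethoxyphenyl]acetaldehyde | O=CCc1cc(OCc2ccccc2)c(OC)c(OC)c1OCc1ccccc1 | intermediate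
12 | 4-(benzyloxy)-2,3-dimethoxy-6-methylidenecyclohexa-2,4-dien-1-one | C=C1C=C(OCc2ccccc2)C(OC)=C(OC)C1=O | intermediate
13 | (2S)-3-[5-(benzyloxy)-2-hydroxy-3,4-dimethoxyphenyl]-2-[2,5-bis(benzyloxy)-3,4-dimethoxyphenyl]propanal | COc1c(OC)c(OCc2ccccc2)cc([C@H](Cc2cc(OCc3ccccc3)c(OC)c(OC)c2O)C=O)c1OCc1ccccc1 | intermediate
14 | (3S)-6-(benzyloxy)-3-[2,5-bis(benzyloxy)-3,4-dimethoxyphenyl]-7,8-dimethoxy-3,4-dihydro-2H-chromen-2-ol (C2 epimers) | COc1c(OC)c(OCc2ccccc2)cc([C@H]2C(O)Oc3c(cc(OCc4ccccc4)c(OC)c3OC)C2)c1OCc1ccccc1 | intermediate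
15 | (3S)-6-(benzyloxy)-3-[2,5-bis(benzyloxy)-3,4-dimethoxyphenyl]-7,8-dimethoxy-3,4-dihydro-2H-chromene | COc1c(OC)c(OCc2ccccc2)cc([C@H]2COc3c(cc(OCc4ccccc4)c(OC)c3OC)C2)c1OCc1ccccc1 | intermediate
16 | 2-[(3S)-6-hydroxy-7,8-dimethoxy-3,4-dihydro-2H-chromen-3-yl]-5,6-dimethoxybenzene-1,4-diol | COc1c(OC)c(O)cc([C@H]2COc3c(cc(O)c(OC)c3OC)C2)c1O | intermediate
17 | 2-[(3S)-6-hydroxy-7,8-dimethoxy-3,4-dihydro-2H-chromen-3-yl]-5,6-dimethoxycyclohexa-2,5-diene-1,4-dione | COC1=C(OC)C(=O)C([C@H]2COc3c(cc(O)c(OC)c3OC)C2)=CC1=O | target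

Total step count: 10
Longest linear sequence: 7 steps (steps 1–4, then 8, 9, 10)

**Steps most likely to fail**

Step 8. The unhindered methide may N-alkylate the secondary-amine catalyst and stop turnover, the arylacetaldehyde may self-condense, or ring-opened lactol may re-enter the enamine manifold and erode the C3 configuration. The fallback sets out from 11 and 6 and comes back at 15, and sets C3 by asymmetric hydrogenation instead of by enamine face control. Aldehyde 11 is condensed with morpholine (toluene, MgSO4) to the enamine 4-[(E)-2-[2,5-bis(benzyloxy)-3,4-dimethoxyphenyl]ethenyl]morpholine F1. F1 is combined stoichiometrically with methide 12 released from 6 (Na2CO3, CH2Cl2/H2O) in the classical enamine/o-quinone methide [4+2] cycloaddition to give racemic 4-[6-(benzyloxy)-3-[2,5-bis(benzyloxy)-3,4-dimethoxyphenyl]-7,8-dimethoxy-3,4-dihydro-2H-chromen-2-yl]morpholine F2. Acid-catalysed loss of morpholine (cat. p-TsOH, toluene, 80 °C) should give 6-(benzyloxy)-3-[2,5-bis(benzyloxy)-3,4-dimethoxyphenyl]-7,8-dimethoxy-4H-chromene F3. Iridium/chiral N,P-ligand (PHOX-type) asymmetric hydrogenation of this trisubstituted aryl enol ether (H2 50 bar, CH2Cl2), with the ligand enantiomer chosen for the 3S product, should deliver 15.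

Step 9. The C2 oxocarbenium ion may lose the acidic benzylic C3 proton to give an enol ether whose reprotonation and reduction would erode the enantiomeric purity, or the ring-opened aldehyde may be over-reduced. The fallback sets out from 14 and comes back at 15; it reopens the pyran ring and closes it again at O1–C2 without touching C3. NaBH4 (MeOH, 0 °C) reduces the open-chain tautomer to (2S)-3-[5-(benzyloxy)-2-hydroxy-3,4-dimethoxyphenyl]-2-[2,5-bis(benzyloxy)-3,4-dimethoxyphenyl]propan-1-ol F4. Intramolecular Mitsunobu etherification (PPh3, DIAD, THF, 0 °C) of the phenol onto the primary alcohol should then give 15.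

Step 3. The hydroxymethyl phenol may condense with a second phenoxide to a diarylmethane, or oligomerize through its quinone methide. The fallback sets out from 4 and comes back at 5. Magnesium-mediated ortho-formylation (MgCl2, Et3N, paraformaldehyde, MeCN, reflux) should give 5-(benzyloxy)-2-hydroxy-3,4-dimethoxybenzaldehyde F5, which NaBH4 (MeOH, 0 °C) reduces to 5.

**Further compounds**
F1 | step 8 | 4-[(E)-2-[2,5-bis(benzyloxy)-3,4-dimethoxyphenyl]ethenyl]morpholine | COc1c(OC)c(OCc2ccccc2)cc(/C=C/N2CCOCC2)c1OCc1ccccc1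
F2 | step 8 | 4-[6-(benzyloxy)-3-[2,5-bis(benzyloxy)-3,4-dimethoxyphenyl]-7,8-dimethoxy-3,4-dihydro-2H-chromen-2-yl]morpholine (racemic) | COc1c(OC)c(OCc2ccccc2)cc(C2Cc3cc(OCc4ccccc4)c(OC)c(OC)c3OC2N2CCOCC2)c1OCc1ccccc1
F3 | step 8 | 6-(benzyloxy)-3-[2,5-bis(benzyloxy)-3,4-dimethoxyphenyl]-7,8-dimethoxy-4H-chromene | COc1c(OC)c(OCc2ccccc2)cc(C2=COc3c(cc(OCc4ccccc4)c(OC)c3OC)C2)c1OCc1ccccc1
F4 | step 9 | (2S)-3-[5-(benzyloxy)-2-hydroxy-3,4-dimethoxyphenyl]-2-[2,5-bis(benzyloxy)-3,4-dimethoxyphenyl]propan-1-ol | COc1c(OC)c(OCc2ccccc2)cc([C@H](Cc2cc(OCc3ccccc3)c(OC)c(OC)c2O)CO)c1OCc1ccccc1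
F5 | step 3 | 5-(benzyloxy)-2-hydroxy-3,4-dimethoxybenzaldehyde | O=Cc1cc(OCc2ccccc2)c(OC)c(OC)c1O
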